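**Retrosynthetic overview**
- The target acid comes from its tert-butyl ester by acidolysis in the last step.
- Key disconnection: the bond between the exocyclic CH2 on lactone C3 and pyrone C4. The CH2 is used as a zinc homoenolate (β-zincio lactone) and pyrone C4 as a vinylogous acyl tosylate, joined by Negishi coupling.
- The homoenolate is made in the same flask from the enolate of (R)-β-(3,4-dimethoxybenzyl)-γ-butyrolactone and one carbenoid CH2, which sets C3 trans to the C4 benzyl group.
- The (R)-lactone comes from a Stobbe half-ester (veratraldehyde + dimethyl succinate) by asymmetric hydrogenation (sets C4) and chemoselective ester reduction with lactonisation.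
- Ring order: γ-butyrolactone first (step 3), 2-pyrone built separately from a dioxinone and di-tert-butyl oxalate (step 4), the two rings joined last (step 6).

Assumption: the (S,S)-Et-DuPhos rhodium catalyst in step 2 is taken, from memory of this substrate class, to give the (R)-acid; the sense is checked by rotation or chiral HPLC on the lactone, and the mirror-image ligand is used if it is the opposite.

**Step 1**
Reactants: 1 3,4-dimethoxybenzaldehyde (veratraldehyde); 2 dimethyl succinate
Product: 3 (E)-4-(3,4-dimethoxyphenyl)-3-(methoxycarbonyl)but-3-enoic acid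
Conditions: NaOMe (2 equiv), MeOH, reflux; then aq HCl
Reagents that add atoms: none
Why: Stobbe condensation: the succinate enolate adds to the aldehyde, the alkoxide lactonises to a paraconate, and E1cB opening gives the E-alkylidene half-ester with only the non-conjugated carboxyl free.

**Step 2**
Reactants: 3 (E)-4-(3,4-dimethoxyphenyl)-3-(methoxycarbonyl)but-3-enoic acid
Product: 4 (R)-3-(3,4-dimethoxybenzyl)-4-methoxy-4-oxobutanoic acid
Conditions: [Rh(cod)((S,S)-Et-DuPhos)]BF4 (0.2 mol%), H2 (5 bar), NaOMe (0.1 equiv), MeOH, 25 °C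
Reagents that add atoms: none
Why: Rhodium-catalysed asymmetric hydrogenation of an itaconate-type half-ester: olefin and carboxylate chelate the cationic rhodium bisphospholane complex, so H2 adds to one face and the stereocenter that becomes lactone C4 is set as R.

**Step 3**
Reactants: 4 (R)-3-(3,4-dimethoxybenzyl)-4-methoxy-4-oxobutanoic acid
Product: 6 (R)-4-(3,4-dimethoxybenzyl)dihydrofuran-2(3H)-one, via hydroxy acid 5 (not isolated)
Conditions: KOH (1 equiv), EtOH; CaCl2, NaBH4, EtOH, −10 °C to rt; then 3 M HCl, 50 °C
Reagents that add atoms: none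
Why: Chemoselective borohydride reduction: Ca(BH4)2 reduces the methyl ester but not the potassium carboxylate, and acid then lactonises hydroxy acid 5 without touching the stereocenter.

**Step 4**
Reactants: 7 2,2,6-trimethyl-4H-1,3-dioxin-4-one; 8 di-tert-butyl oxalate
Product: 10 tert-butyl 4-hydroxy-2-oxo-2H-pyran-6-carboxylate, via acylated dioxinone 9 (not isolated)
Conditions: LiN(SiMe3)2 (2.2 equiv), THF, −78 °C; 8, −78 to 0 °C; cold 1 M HCl; crude in PhMe, 110 °C
Reagents that add atoms: none
Why: Vinylogous Claisen γ-acylation of the dioxinone lithium dienolate by the oxalate, then thermal retro-hetero-Diels–Alder loss of acetone to an acylketene that is trapped by the α-keto ester enol to close the 4-hydroxy-2-pyrone ring.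

**Step 5**
Reactants: 10 tert-butyl 4-hydroxy-2-oxo-2H-pyran-6-carboxylate
Product: 11 tert-butyl 2-oxo-4-(tosyloxy)-2H-pyran-6-carboxylate
Conditions: TsCl, Et3N, CH2Cl2, 0 °C to rt
Reagents that add atoms: p-toluenesulfonyl chloride, Cc1ccc(S(=O)(=O)Cl)cc1
Why: O-sulfonylation of the acidic vinylogous carboxylic acid OH gives a vinylogous acyl tosylate whose C4–O bond undergoes oxidative addition to zerovalent palladium.

**Step 6**
Reactants: 6 (R)-4-(3,4-dimethoxybenzyl)dihydrofuran-2(3H)-one; 11 tert-butyl 2-oxo-4-(tosyloxy)-2H-pyran-6-carboxylate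
Product: 14 tert-butyl 4-{[(3R,4R)-4-(3,4-dimethoxybenzyl)-2-oxotetrahydrofuran-3-yl]methyl}-2-oxo-2H-pyran-6-carboxylate, via lithium enolate 12 (not isolated), via zinc homoenolate 13 (not isolated)
Conditions: LiN(SiMe3)2 (1.05 equiv), THF, −78 °C; ICH2ZnI (1.1 equiv, from Zn dust and CH2I2 in THF), −78 to 0 °C; then 11 (1.1 equiv), Pd2(dba)3 (2.5 mol%), SPhos (10 mol%), DMF, 25 °C
Reagents that add atoms: (iodomethyl)zinc iodide, IC[Zn]I (prepared from diiodomethane, ICI, and zinc dust)
Why: Proposed new method: enolate 12 binds ICH2ZnI as a lithium zincate, and 1,2-migration of the enolate carbon to the carbenoid carbon with loss of iodide (or cyclopropanation of the enolate and opening of the zinc cyclopropanolate at its unsubstituted bond) gives the carbonyl-chelated β-zincio lactone 13, the CH2 entering anti to the C4 benzyl group so that C3 is set trans; this homoenolate carbon (normally the electrophilic β-position of an α-methylene lactone) is then joined to the normally electrophilic pyrone C4 by Negishi coupling under neutral conditions that leave the pyrone, the tert-butyl ester and C3 untouched; closest known reaction types are the methylene homologation of lithium enolates with iodomethylzinc reagents to zinc homoenolates and the Negishi coupling of β-zincio esters with vinyl and aryl sulfonates and halides.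

**Step 7**
Reactants: 14 tert-butyl 4-{[(3R,4R)-4-(3,4-dimethoxybenzyl)-2-oxotetrahydrofuran-3-yl]methyl}-2-oxo-2H-pyran-6-carboxylate
Product: 15 4-{[(3R,4R)-4-(3,4-dimethoxybenzyl)-2-oxotetrahydrofuran-3-yl]methyl}-2-oxo-2H-pyran-6-carboxylic acid (CNP0526356.1)
Conditions: TFA/CH2Cl2 (1:3), 0 °C to rt
Reagents that add atoms: none
Why: Acid-mediated tert-butyl ester cleavage (E1 loss of isobutene); the lactone, pyrone and aryl methyl ethers are acid-stable and, with no base present, C3 is not epimerised.

**Compound list**
1 | 3,4-dimethoxybenzaldehyde (veratraldehyde) | COc1ccc(C=O)cc1OC | starting material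
2 | dimethyl succinate | COC(=O)CCC(=O)OC | starting material
3 | (E)-4-(3,4-dimethoxyphenyl)-3-(methoxycarbonyl)but-3-enoic acid | COC(=O)/C(CC(=O)O)=C/c1ccc(OC)c(OC)c1 | intermediate
4 | (R)-3-(3,4-dimethoxybenzyl)-4-methoxy-4-oxobutanoic acid | COC(=O)[C@@H](CC(=O)O)Cc1ccc(OC)c(OC)c1 | intermediate
5 | (R)-4-(3,4-dimethoxyphenyl)-3-(hydroxymethyl)butanoic acid (hydroxy acid) | OC[C@@H](CC(=O)O)Cc1ccc(OC)c(OC)c1 | intermediate
6 | (R)-4-(3,4-dimethoxybenzyl)dihydrofuran-2(3H)-one | COc1ccc(C[C@H]2COC(=O)C2)cc1OC | intermediate
7 | 2,2,6-trimethyl-4H-1,3-dioxin-4-one | CC1=CC(=O)OC(C)(C)O1 | starting material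
8 | di-tert-butyl oxalate | CC(C)(C)OC(=O)C(=O)OC(C)(C)C | starting material
9 | tert-butyl 3-(2,2-dimethyl-4-oxo-4H-1,3-dioxin-6-yl)-2-oxopropanoate (acylated dioxinone) | CC(C)(C)OC(=O)C(=O)CC1=CC(=O)OC(C)(C)O1 | intermediate
10 | tert-butyl 4-hydroxy-2-oxo-2H-pyran-6-carboxylate | CC(C)(C)OC(=O)c1cc(O)cc(=O)o1 | intermediate
11 | tert-butyl 2-oxo-4-(tosyloxy)-2H-pyran-6-carboxylate | Cc1ccc(S(=O)(=O)Oc2cc(C(=O)OC(C)(C)C)oc(=O)c2)cc1 | intermediate
12 | lithium enolate of 6: lithium (R)-4-(3,4-dimethoxybenzyl)-4,5-dihydrofuran-2-olate | COc1ccc(C[C@H]2COC(O[Li])=C2)cc1OC | intermediate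
13 | zinc homoenolate: {[(3R,4R)-4-(3,4-dimethoxybenzyl)-2-oxotetrahydrofuran-3-yl]methyl}zinc iodide (3,4-trans) | COc1ccc(C[C@H]2COC(=O)[C@@H]2C[Zn]I)cc1OC | intermediate
14 | tert-butyl 4-{[(3R,4R)-4-(3,4-dimethoxybenzyl)-2-oxotetrahydrofuran-3-yl]methyl}-2-oxo-2H-pyran-6-carboxylate | COc1ccc(C[C@H]2COC(=O)[C@@H]2Cc2cc(C(=O)OC(C)(C)C)oc(=O)c2)cc1OC | intermediate
15 | 4-{[(3R,4R)-4-(3,4-dimethoxybenzyl)-2-oxotetrahydrofuran-3-yl]methyl}-2-oxo-2H-pyran-6-carboxylic acid (CNP0526356.1) | COc1ccc(C[C@H]2COC(=O)[C@@H]2Cc2cc(C(=O)O)oc(=O)c2)cc1OC | target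

**Totals**
Total step count: 7. Longest linear sequence: 5 steps (steps 1, 2, 3, 6, 7, from veratraldehyde).

**Three steps most likely to fail**

Step 6 is the main risk. The one-pot enolate-to-homoenolate homologation may give O-alkylation or double homologation. Leftover carbenoid may interfere with the palladium catalyst, and leftover enolate 12 may attack tosylate 11 directly. The fallback sets out from 6 and comes back at 13. The enolate of 6 (LiN(SiMe3)2, THF, −78 °C) is treated with gaseous formaldehyde to give, by aldol addition anti to the C4 benzyl group, the trans hydroxymethyl lactone F1. An Appel reaction (I2, PPh3, imidazole, CH2Cl2) converts it into the iodomethyl lactone F2. Insertion of iodine-activated zinc dust in DMF at rt then gives zinc homoenolate 13 free of carbenoid and base, and 13 is coupled with 11 under the palladium conditions of step 6.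

Step 4 is the second risk. γ-Acylation of the dioxinone dienolate by the hindered oxalate may be slow or give double addition, and the tert-butyl ester may suffer at 110 °C. The fallback sets out from 8 and comes back at 10. The dianion of ethyl acetoacetate (NaH, then n-BuLi, THF, 0 °C) is acylated at its terminal carbon by 8 at −78 °C to give the triketo diester F3. This is lactonised through its enol oxygen with DBU in toluene at 80 °C, with loss of ethanol, to give 10.

Step 2 is the third risk. The enantiomeric excess or the sense of induction with this electron-rich substrate may not be as assumed. The fallback sets out from 3 and comes back at 4. Hydrogenation over Pd/C (H2, 1 atm, MeOH) gives the racemic half-ester F4. This is resolved by crystallisation of the 1-phenylethylammonium salt F5 from iPrOH/EtOAc to constant rotation (amine enantiomer chosen so that the salt of the R acid is the less soluble). 1 M HCl then frees 4.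

**Further compounds**
F1 | step 6 | (3S,4R)-4-(3,4-dimethoxybenzyl)-3-(hydroxymethyl)dihydrofuran-2(3H)-one | COc1ccc(C[C@H]2COC(=O)[C@@H]2CO)cc1OC
F2 | step 6 | (3R,4R)-4-(3,4-dimethoxybenzyl)-3-(iodomethyl)dihydrofuran-2(3H)-one | COc1ccc(C[C@H]2COC(=O)[C@@H]2CI)cc1OC
F3 | step 4 | 1-tert-butyl 6-ethyl 2,4-dioxohexanedioate | CCOC(=O)CC(=O)CC(=O)C(=O)OC(C)(C)C
F4 | step 2 | racemic 3-(3,4-dimethoxybenzyl)-4-methoxy-4-oxobutanoic acid | COC(=O)C(CC(=O)O)Cc1ccc(OC)c(OC)c1
F5 | step 2 | 1-phenylethylammonium (R)-3-(3,4-dimethoxybenzyl)-4-methoxy-4-oxobutanoate (hand of the amine not drawn) | COC(=O)[C@@H](CC(=O)[O-])Cc1ccc(OC)c(OC)c1.CC([NH3+])c1ccccc1
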